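The question concerns 15 min, and the dusk run, which is this same flask followed so far, stops at 5.00 min.

- dusk: left-handed substrate 0.50 M; right-handed substrate 0.50 M; partner 1.5 M; precatalyst 25 mM; added ligand 48 mM; the very flask that is asked about, followed so far
- flask: left-handed substrate 0.50 M; partner 1.50 M; precatalyst 25 mM; added ligand 48 mM; right-handed substrate 0.50 M; time 15 min

dusk run (percent of the left-handed substrate and right-handed substrate together charged)

| time / min | left-handed substrate / % | right-handed substrate / % | left-handed product / % |
|---|---|---|---|
| 0.333 | 50.0 | 50.5 | 0 |
| 0.667 | 49.6 | 50.2 | 1.0 |
| 1.00 | 49.3 | 48.9 | 1.3 |
| 1.50 | 48.7 | 49.8 | 0.6 |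
| 2.50 | 47.7 | 49.3 | 3.1 |
| 5.00 | 46.6 | 47.5 | 4.5 |

(each reading ± 0.5 percentage points)

- part of the left-handed substrate and right-handed substrate charged together that has reacted at 15 min
- excess of left-handed product over right-handed product in the product at 15 min
- excess of right-handed substrate over left-handed substrate among what is left of the two at 15 min

- catalyst is single-handed; left-handed substrate and right-handed substrate are mirror images of each other, charged as a racemate, each of them at the stated concentration
- steps under discussion: partner + catalyst + left-handed substrate -> catalyst + left-handed product; partner + catalyst + right-handed substrate -> catalyst + right-handed product; left-handed substrate <-> right-handed substrate; partner + precatalyst -> catalyst + spent reagent; catalyst + added ligand <-> idle complex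
- an excess is the difference of the two amounts in percent of their sum
- an excess is below zero if the other one leads

In the dusk run at 5.00 min the two substrates together read 94.1% of the charge. If this pool loses the same share in equal times, its pool half-life (a pseudo-first-order half-life), read from that reading, is 57.0 min. The asked time is 0.263 of these, so this reckoning gives the reacted part of the charge, c, near 16.7%.

In the dusk run at 5.00 min the left-handed product reads 4.5%, which puts the product excess, eP, near 52.5%, with wide scatter. Two extreme flasks frame the excess of right-handed substrate, eS. With no exchange between the substrates, eS equals that excess times c/(1−c), or 10.5% at the asked time and 3.29% at 5.00 min. With instant exchange, the substrates fall together and eS stays at zero. The dusk run's substrate excess at 5.00 min reads 0.956%, less than the first extreme and nearer the second. This reckoning therefore commits to the second side, with eS near that reading.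

The forecast gives c 16% (11% to 23%), eP 38% (20% to 55%) and eS 5.5% (1% to 10%), judging that “some racemization is possible”. Its eP is lower than this reckoning's, and its eS is higher.

    partner + catalyst + left-handed substrate → catalyst + left-handed product (k = 0.0140 /M²/s)
    partner + catalyst + right-handed substrate → catalyst + right-handed product (k = 0.00460 /M²/s)
    left-handed substrate ⇌ right-handed substrate (k = 0.00860 /s)
    partner + precatalyst → catalyst + spent reagent (k = 0.0200 /M/s)
    catalyst + added ligand ⇌ idle complex, settled at all times (K = 8.70 /M)

The asked flask gives c 18.4%, eP 50.1% and eS 0.654%, so the forecast's eP stands 12 percentage points low, while the c reckoned from 0.263 pool half-lives stands 1.7 points below the flask's. A neighbouring flask, with its other charges and the time as in the recipe, holds 0.10 M of precatalyst, 4.00 times the asked flask's charge. If the pool's rate grows in step with the precatalyst charge, dividing the pool half-life by that factor gives 14.2 min, so the asked time counts 1.05 of them and the reckoned c is 51.8%. That neighbouring flask gives c 50.4%.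

(The runs come from a simulation on assumed constants; the scatter is artificial.)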